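**Retrosynthetic overview**
- The target is the 15-O-formate of (13S)-15-hydroxylabd-7-en-17-oic acid; formylation is last, and the C17 acid comes from the C8 methyl of (13S)-labd-7-en-15-ol by allylic oxidation (SeO2, then NaClO2).
- Key disconnection C12–C13: an α-lithiated N-Boc-N-aryl crotylamine·(−)-sparteine complex (chiral homoenolate, d3 equivalent of butanal) is alkylated at its γ-carbon by a C12 primary iodide. This joins the β-carbon of a masked aldehyde to an alkyl-halide carbon and sets C13.
- The iodide comes from (+)-sclareolide by acid-mediated lactone opening/dehydration to the Δ7 ester, reduction and iodination.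
- No ring is built: the trans-decalin (C5, C9, C10) is taken intact from sclareolide; only the lactone ring is opened.

Assumption: (−)-sparteine is taken to direct lithiation/γ-alkylation of the crotyl carbamate with the same facial sense as in the known 3-aryl series (predicting 13S); if 13R is found, commercial (+)-sparteine is used instead.

**Step 1**
Reactants: 1 (+)-sclareolide
Product: 2 methyl 13,14,15,16-tetranorlabd-7-en-12-oate
Conditions: conc. H2SO4 (cat.), MeOH, reflux; AgNO3–SiO2 chromatography to remove Δ8(9)/Δ8(17) isomers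
Reagents that add atoms: methanol, CO
Why: Acid ionises the tertiary C8–O bond of the lactone (E1 dehydration), the C8 cation loses an axial H-7 to give mainly the trisubstituted Δ7 alkene and the freed acid is trapped by Fischer esterification, so C5, C9 and C10 remain as in sclareolide.

**Step 2**
Reactants: 2 methyl 13,14,15,16-tetranorlabd-7-en-12-oate
Product: 3 13,14,15,16-tetranorlabd-7-en-12-ol
Conditions: LiAlH4, THF, 0 °C to rt; Fieser work-up
Reagents that add atoms: none
Why: Hydride reduction of the ester to the primary alcohol leaves the isolated trisubstituted alkene and all stereocentres untouched.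

**Step 3**
Reactants: 3 13,14,15,16-tetranorlabd-7-en-12-ol
Product: 4 12-iodo-13,14,15,16-tetranorlabd-7-ene
Conditions: PPh3, I2, imidazole premixed in CH2Cl2 at 0 °C; then 3, 0 °C to rt
Reagents that add atoms: iodine, II
Why: Appel-type (Garegg–Samuelsson) iodination proceeds by SN2 displacement of the alkoxyphosphonium at primary C12, and pre-forming Ph3PI2 leaves no free iodine for iodoetherification onto the Δ7 alkene.

**Step 4**
Reactants: 5 tert-butyl N-(4-methoxyphenyl)carbamate; 6 (E)-1-bromobut-2-ene
Product: 8 tert-butyl N-[(2E)-but-2-en-1-yl]-N-(4-methoxyphenyl)carbamate, via sodium carbamate salt 7 (not isolated)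
Conditions: NaH, DMF, 0 °C; then 6, 0 °C to rt; E isomer purified by chromatography
Reagents that add atoms: sodium hydride, [Na+].[H-] (supplies Na of intermediate 7 only)
Why: SN2 N-alkylation of the carbamate anion at the primary allylic carbon keeps the E alkene geometry.

**Step 5**
Reactants: 8 tert-butyl N-[(2E)-but-2-en-1-yl]-N-(4-methoxyphenyl)carbamate (1.5 equiv); 4 12-iodo-13,14,15,16-tetranorlabd-7-ene
Product: 10 tert-butyl N-(4-methoxyphenyl)-N-[(13S,14Z)-labda-7,14-dien-15-yl]carbamate, via lithiated carbamate 9 (not isolated)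
Conditions: n-BuLi, (−)-sparteine, PhMe, −78 °C, 1 h; then 4, −78 °C, 8 h; MeOH quench
Reagents that add atoms: n-butyllithium, [Li]CCCC (supplies Li of intermediate 9 only)
Why: (−)-Sparteine-mediated asymmetric α-lithiation of the N-Boc-N-aryl allylamine gives a configurationally stable allyllithium that acts as a chiral homoenolate (d3) equivalent and is alkylated by the primary iodide at its γ-carbon anti to lithium (Beak lithiation–substitution, anti-SE2′), so the ligand-controlled face of attack on the E-crotyl terminus sets C13 as S and the masked aldehyde emerges as a Z-enecarbamate.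

**Step 6**
Reactants: 10 tert-butyl N-(4-methoxyphenyl)-N-[(13S,14Z)-labda-7,14-dien-15-yl]carbamate
Product: 12 (13S)-labd-7-en-15-ol, via (13S)-labd-7-en-15-al 11 (not isolated)
Conditions: 2 M HCl, THF, rt; extractive work-up; then NaBH4, MeOH, 0 °C
Reagents that add atoms: water, O
Why: Acid hydrolysis of the enecarbamate (C14 protonation, then hydrolysis of the N-acyliminium ion) releases the β-branched aldehyde and carbamate 5, and NaBH4 reduces the crude aldehyde, C13 being β to the carbonyl and so not epimerisable.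

**Step 7**
Reactants: 12 (13S)-labd-7-en-15-ol
Product: 13 (13S)-15-hydroxylabd-7-en-17-al
Conditions: SeO2 (1.5 equiv), 1,4-dioxane, 90 °C
Reagents that add atoms: selenium dioxide, O=[Se]=O
Why: Riley allylic oxidation (ene reaction then [2,3]-shift) attacks α to the more substituted alkene carbon with CH3 preferred over the hindered C9 methine, as in the drimenyl acetate to 12-al precedent, giving the Δ7 enal without touching the saturated primary alcohol or any stereocentre.

**Step 8**
Reactants: 13 (13S)-15-hydroxylabd-7-en-17-al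
Product: 14 (13S)-15-hydroxylabd-7-en-17-oic acid
Conditions: NaClO2, NaH2PO4, 2-methyl-2-butene, t-BuOH/H2O, rt
Reagents that add atoms: sodium chlorite, [Na+].[O-]Cl=O
Why: Pinnick oxidation converts the enal into the α,β-unsaturated acid without oxidising the primary alcohol or moving the double bond, the scavenger removing HOCl.

**Step 9**
Reactants: 14 (13S)-15-hydroxylabd-7-en-17-oic acid
Product: 15 (13S)-15-(formyloxy)labd-7-en-17-oic acid
Conditions: HCO2H (98%, neat), 50 °C; aqueous work-up
Reagents that add atoms: formic acid, O=CO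
Why: Fischer esterification of the primary alcohol in neat formic acid gives the formate, while the conjugated acid stays free because any mixed anhydride hydrolyses on work-up and the deactivated Δ7 alkene does not isomerise.

**Compound list**
1 | (+)-sclareolide (8α,12-epoxy-13,14,15,16-tetranorlabdan-12-one; 5α-H, 9α-H, 10β-Me, 8β-Me) | O=C1C[C@H]2[C@](C)(O1)CC[C@H]3C(C)(C)CCC[C@]23C | starting material
2 | methyl (5S,9S,10S)-13,14,15,16-tetranorlabd-7-en-12-oate | COC(=O)C[C@H]1C(C)=CC[C@H]2C(C)(C)CCC[C@]12C | intermediate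
3 | (5S,9S,10S)-13,14,15,16-tetranorlabd-7-en-12-ol | OCC[C@H]1C(C)=CC[C@H]2C(C)(C)CCC[C@]12C | intermediate
4 | (5S,9S,10S)-12-iodo-13,14,15,16-tetranorlabd-7-ene | ICC[C@H]1C(C)=CC[C@H]2C(C)(C)CCC[C@]12C | intermediate
5 | tert-butyl N-(4-methoxyphenyl)carbamate | COc1ccc(NC(=O)OC(C)(C)C)cc1 | starting material
6 | (E)-1-bromobut-2-ene (crotyl bromide) | C/C=C/CBr | starting material
7 | sodium salt of tert-butyl N-(4-methoxyphenyl)carbamate | [Na+].COc1ccc([N-]C(=O)OC(C)(C)C)cc1 | intermediate
8 | tert-butyl N-[(2E)-but-2-en-1-yl]-N-(4-methoxyphenyl)carbamate | C/C=C/CN(C(=O)OC(C)(C)C)c1ccc(OC)cc1 | intermediate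
9 | tert-butyl N-[(1R,2E)-1-lithiobut-2-en-1-yl]-N-(4-methoxyphenyl)carbamate, held as its (−)-sparteine complex (configuration as required for anti-SE2′ delivery of 13S) | C/C=C/[C@@H]([Li])N(C(=O)OC(C)(C)C)c1ccc(OC)cc1 | intermediate
10 | tert-butyl N-(4-methoxyphenyl)-N-[(5S,9S,10S,13S,14Z)-labda-7,14-dien-15-yl]carbamate | C[C@H](/C=C\N(C(=O)OC(C)(C)C)c1ccc(OC)cc1)CC[C@H]1C(C)=CC[C@H]2C(C)(C)CCC[C@]12C | intermediate
11 | (5S,9S,10S,13S)-labd-7-en-15-al | C[C@H](CC=O)CC[C@H]1C(C)=CC[C@H]2C(C)(C)CCC[C@]12C | intermediate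
12 | (5S,9S,10S,13S)-labd-7-en-15-ol | C[C@H](CCO)CC[C@H]1C(C)=CC[C@H]2C(C)(C)CCC[C@]12C | intermediate
13 | (5S,9R,10S,13S)-15-hydroxylabd-7-en-17-al | C[C@H](CCO)CC[C@H]1C(C=O)=CC[C@H]2C(C)(C)CCC[C@]12C | intermediate
14 | (5S,9R,10S,13S)-15-hydroxylabd-7-en-17-oic acid | C[C@H](CCO)CC[C@H]1C(C(=O)O)=CC[C@H]2C(C)(C)CCC[C@]12C | intermediate
15 | (5S,9R,10S,13S)-15-(formyloxy)labd-7-en-17-oic acid (CNP0185418.1) | C[C@H](CCOC=O)CC[C@H]1C(C(=O)O)=CC[C@H]2C(C)(C)CCC[C@]12C | target

**Step count**
Total steps: 9. Longest linear sequence: 8 (steps 1, 2, 3, 5, 6, 7, 8, 9; step 4 is a one-step side branch).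

**Three steps most likely to fail, each with a fallback**

Step 5 (key coupling). Risks are low reactivity of the sparteine-bound allyllithium toward an unactivated primary iodide, α- versus γ-alkylation, and an enantiomeric ratio or facial sense that differs for the crotyl case; the C13 configuration should be checked on 12 (for example by Mosher ester analysis). The fallback sets out from 4 and reverses the roles of the partners. Magnesium insertion (Mg, Et2O) gives the Grignard reagent 12-(iodomagnesio)-13,14,15,16-tetranorlabd-7-ene F4. A CuBr·SMe2/Josiphos-catalysed asymmetric conjugate addition of F4 to S-ethyl (E)-but-2-enethioate (t-BuOMe, −75 °C; ligand enantiomer chosen on a model to give 13S) gives S-ethyl (13S)-labd-7-ene-15-thioate F5. LiAlH4 reduction of F5 comes back to the route at 12.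

Step 1 (regiochemistry of the lactone opening). Risk is a Δ7/Δ8(9)/Δ8(17) mixture that is poor in the Δ7 isomer or hard to separate. The fallback sets out from 1. KOH in MeOH gives potassium 8α-hydroxy-13,14,15,16-tetranorlabdan-12-oate F1, which is methylated in the same pot with MeI/DMF to methyl 8α-hydroxy-13,14,15,16-tetranorlabdan-12-oate F2. Kinetic, non-acidic dehydration (SOCl2, pyridine, CH2Cl2, −78 °C) gives the exocyclic isomer methyl 13,14,15,16-tetranorlabd-8(17)-en-12-oate F3. RhCl3·3H2O in EtOH (metal-hydride isomerisation, stopped at the trisubstituted alkene) then moves the double bond into the ring and comes back at 2.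

Step 7 (SeO2 oxidation). Risks are modest yield, partial stop at the allylic alcohol, and competing oxidation at C6 or C9. The fallback sets out from 12 and replaces the ene-type oxidation by allylic metalation. Schlosser base (n-BuLi/KOt-Bu, hexane, rt, excess) forms the alkoxide and deprotonates the C17 methyl to give the 15-O,17-C-dipotassio derivative of (13S)-labd-7-en-15-ol F6. B(OMe)3 at −78 °C gives the dimethyl (13S)-15-[(dimethoxyboryl)oxy]labd-7-en-17-ylboronate F7. NaOH/H2O2 oxidation gives (13S)-labd-7-ene-15,17-diol F8. MnO2 in CH2Cl2 oxidises only the allylic alcohol of F8 and comes back at 13.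

**Further compounds**
F1 | step 1 | potassium 8α-hydroxy-13,14,15,16-tetranorlabdan-12-oate | [K+].[O-]C(=O)C[C@H]1[C@](C)(O)CC[C@H]2C(C)(C)CCC[C@]12C
F2 | step 1 | methyl 8α-hydroxy-13,14,15,16-tetranorlabdan-12-oate | COC(=O)C[C@H]1[C@](C)(O)CC[C@H]2C(C)(C)CCC[C@]12C
F3 | step 1 | methyl 13,14,15,16-tetranorlabd-8(17)-en-12-oate | COC(=O)C[C@H]1C(=C)CC[C@H]2C(C)(C)CCC[C@]12C
F4 | step 5 | 12-(iodomagnesio)-13,14,15,16-tetranorlabd-7-ene | I[Mg]CC[C@H]1C(C)=CC[C@H]2C(C)(C)CCC[C@]12C
F5 | step 5 | S-ethyl (13S)-labd-7-ene-15-thioate | C[C@H](CC(=O)SCC)CC[C@H]1C(C)=CC[C@H]2C(C)(C)CCC[C@]12C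
F6 | step 7 | 15-O,17-C-dipotassio derivative of (13S)-labd-7-en-15-ol | C[C@H](CCO[K])CC[C@H]1C(C[K])=CC[C@H]2C(C)(C)CCC[C@]12C
F7 | step 7 | dimethyl (13S)-15-[(dimethoxyboryl)oxy]labd-7-en-17-ylboronate | C[C@H](CCOB(OC)OC)CC[C@H]1C(CB(OC)OC)=CC[C@H]2C(C)(C)CCC[C@]12C
F8 | step 7 | (13S)-labd-7-ene-15,17-diol | C[C@H](CCO)CC[C@H]1C(CO)=CC[C@H]2C(C)(C)CCC[C@]12C
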